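**Plan**

- Ring numbering used throughout: C1 ketone, C2 N‑bearing carbon, C3, C4 carbinol, C5/C6 oxirane carbons. The retrosynthesis cuts (i) the triene between its second and third carbon counted from C4 (Stille), (ii) the C2–N enamide bond (Pd amidation of an enol triflate), (iii) the oxirane (enone epoxidation), (iv) the C1–O and C4–O bonds together (singlet‑oxygen [4+2]) and (v) the C4–C(sp) bond (Sonogashira on a bromodiene).
- Enabling feature: the oxygens on C1 and C4 stand 1,4 to each other across the C5–C6 unit and C4 has no hydrogen. The six‑membered ring is therefore the base‑opened form of a cyclohexadiene 1,4‑endoperoxide whose only bridgehead hydrogen sits on C1.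
- Forward order: microbial bromo cis‑diol → acetonide → alkynyl diene → endoperoxide (the carbocycle is there from the start; the peroxide ring is the only ring closed, and it is opened again) → hydroxy enone → syn epoxide → diosphenol triflate → enamide → vinylstannane, joined last to a separately made bromodienamide.
- Stereochemistry: the enzymatic cis‑diol is the only chiral source. Its acetonide sends oxygen to the anti face and sets C4; the C4 hydroxyl and the acetonide together set the oxirane syn to the hydroxyl; the diol carbons are then erased. Alkene geometry comes from Wittig/HWE reactions, syn‑hydrostannation and stereoretentive couplings.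

Key step: step 3

Assumption: glutaconaldehyde potassium salt, (triphenylphosphoranylidene)acetaldehyde and diethyl (2‑amino‑2‑oxoethyl)phosphonate are taken as catalogue reagents.

**Route**

Step 1
Reactants: 1 (1S,2S)-3-bromocyclohexa-3,5-diene-1,2-diol; 2 2,2-dimethoxypropane
Product: 3 (3aS,7aS)-4-bromo-2,2-dimethyl-3a,7a-dihydro-1,3-benzodioxole
Conditions: 2,2-dimethoxypropane, p-TsOH (cat.), acetone, 0 °C → rt; used directly
Reagents that add atoms: none
Why: Acid-catalysed acetonide formation (transketalisation) on the cis-1,2-diol is routine for arene cis-dihydrodiols, leaves both carbinol centres untouched and gives a diene that is carried on at once because it dimerises on standing.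

Step 2
Reactants: 3 (3aS,7aS)-4-bromo-2,2-dimethyl-3a,7a-dihydro-1,3-benzodioxole; 4 ethynyltrimethylsilane
Product: 5 (3aR,7aS)-2,2-dimethyl-4-[(trimethylsilyl)ethynyl]-3a,7a-dihydro-1,3-benzodioxole
Conditions: PdCl2(PPh3)2 (cat.), CuI (cat.), Et3N, THF, rt
Reagents that add atoms: none
Why: Sonogashira coupling of the alkenyl bromide with the terminal alkyne is established for halodiene acetonides of this type and should install the masked two-carbon arm at the future C4 with the dioxolane stereocentres unaffected.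

Step 3
Reactants: 5 (3aR,7aS)-2,2-dimethyl-4-[(trimethylsilyl)ethynyl]-3a,7a-dihydro-1,3-benzodioxole; 6 dioxygen (as singlet oxygen)
Product: 7 (3aS,4R,7R,7aR)-2,2-dimethyl-4-[(trimethylsilyl)ethynyl]-3a,4,7,7a-tetrahydro-4,7-epidioxy-1,3-benzodioxole (peroxide bridge from C1 to C4 of the target ring, anti to the dioxolane)
Conditions: O2, tetraphenylporphyrin (cat.), visible light, CH2Cl2, −78 °C
Reagents that add atoms: none
Why: Visible-light sensitisation converts ground-state O2 to singlet oxygen, which adds as a 2π component in a concerted suprafacial [4+2] cycloaddition to the termini of the ring diene (the alkynyl-bearing carbon and the CH next to the dioxolane), forming the C4–O and C1–O bonds at once. The closest known reaction type is the dye-sensitised photooxygenation of cyclohexa-1,3-dienes, including acetonides of arene cis-dihydrodiols, to bicyclic endoperoxides. The six-membered 1,2-dioxine ring is closed by this cycloaddition itself (intermolecular [4+2], both C–O bonds to the same face), which makes the 2,3-dioxabicyclo[2.2.2]oct-5-ene. Both new stereocentres, C1 and C4, are controlled by the cis-fused dioxolane: its endo methyl group and ring oxygens block the syn face, so oxygen enters anti and C4 receives its final configuration. The step needs facial selectivity and cycloaddition in preference to ene or [2+2] pathways; the s-cis geometry is locked by the ring, the only allylic hydrogens are the dioxolane methines, and the silyl-capped alkyne is unreactive toward singlet oxygen. Working at −78 °C keeps the diene from dimerising and the peroxide from rearranging to a bis-epoxide.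

Step 4
Reactants: 7 (3aS,4R,7R,7aR)-2,2-dimethyl-4-[(trimethylsilyl)ethynyl]-3a,4,7,7a-tetrahydro-4,7-epidioxy-1,3-benzodioxole
Product: 8 (3aR,7R,7aS)-7-hydroxy-2,2-dimethyl-7-[(trimethylsilyl)ethynyl]-7,7a-dihydro-1,3-benzodioxol-4(3aH)-one
Conditions: Et3N, CH2Cl2, 0 °C
Reagents that add atoms: none
Why: Kornblum–DeLaMare rearrangement, in which the amine removes the only bridgehead hydrogen (C1–H) as the O–O bond breaks, should give the C1 ketone and leave the C4–O bond, and hence the C4 configuration, intact.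

Step 5
Reactants: 8 (3aR,7R,7aS)-7-hydroxy-2,2-dimethyl-7-[(trimethylsilyl)ethynyl]-7,7a-dihydro-1,3-benzodioxol-4(3aH)-one
Product: 9 (3aR,5R,6S,7S,7aS)-5,6-epoxy-7-hydroxy-2,2-dimethyl-7-[(trimethylsilyl)ethynyl]hexahydro-1,3-benzodioxol-4-one (oxirane syn to the hydroxyl, anti to the dioxolane)
Conditions: t-BuOOH (in decane), DBU, CH2Cl2, −10 → 0 °C
Reagents that add atoms: tert-butyl hydroperoxide, CC(C)(C)OO
Why: Weitz–Scheffer nucleophilic epoxidation of the enone, in which tert-butyl peroxide anion adds to C5 on the face of the hydrogen-bonding C4 hydroxyl and away from the dioxolane, should set C5 and C6 with the oxirane syn to the C4–OH, while the aprotic amidine/hydroperoxide medium spares the alkynylsilane and is too weakly basic to enolise C2.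

Step 6
Reactants: 9 (3aR,5R,6S,7S,7aS)-5,6-epoxy-7-hydroxy-2,2-dimethyl-7-[(trimethylsilyl)ethynyl]hexahydro-1,3-benzodioxol-4-one
Product: 11 (1R,5S,6S)-5-hydroxy-2-oxo-5-[(trimethylsilyl)ethynyl]-7-oxabicyclo[4.1.0]hept-3-en-3-yl trifluoromethanesulfonate, via diosphenol 10 (not isolated)
Conditions: DBU, CH2Cl2, −20 → 0 °C; then PhNTf2, 0 °C → rt
Reagents that add atoms: N-phenylbis(trifluoromethanesulfonimide), O=S(=O)(N(c1ccccc1)S(=O)(=O)C(F)(F)F)C(F)(F)F
Why: E1cB β-elimination of the α,β-isopropylidenedioxy ketone (enolisation at C2 is far easier than at the oxirane C6–H, the C3 oxygen leaves and the hemiketal alkoxide sheds acetone) gives the diosphenolate, which is O-triflated in the same flask by PhNTf2 without touching the tertiary alcohol or the C4, C5 and C6 centres.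

Step 7
Reactants: 12 cyclohexanecarbaldehyde; 13 (triphenylphosphoranylidene)acetaldehyde
Product: 14 (E)-3-cyclohexylprop-2-enal
Conditions: toluene, 80 °C
Reagents that add atoms: none
Why: Wittig olefination with the stabilised formylmethylene ylide should give the (E)-enal, the product being less electrophilic than the starting aldehyde so that double homologation stays minor.

Step 8
Reactants: 14 (E)-3-cyclohexylprop-2-enal; 15 diethyl (2-amino-2-oxoethyl)phosphonate
Product: 16 (2E,4E)-5-cyclohexylpenta-2,4-dienamide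
Conditions: NaH, THF, 0 °C; then 14, 0 °C → rt
Reagents that add atoms: none
Why: Horner–Wadsworth–Emmons olefination of the enal with the carbamoylmethyl phosphonate anion is (E)-selective and delivers the primary (2E,4E)-dienamide directly.

Step 9
Reactants: 11 (1R,5S,6S)-5-hydroxy-2-oxo-5-[(trimethylsilyl)ethynyl]-7-oxabicyclo[4.1.0]hept-3-en-3-yl trifluoromethanesulfonate; 16 (2E,4E)-5-cyclohexylpenta-2,4-dienamide
Product: 17 (2E,4E)-5-cyclohexyl-N-{(1R,5S,6S)-5-hydroxy-2-oxo-5-[(trimethylsilyl)ethynyl]-7-oxabicyclo[4.1.0]hept-3-en-3-yl}penta-2,4-dienamide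
Conditions: Pd2(dba)3 (cat.), Xantphos, Cs2CO3, anhydrous 1,4-dioxane, 40 °C
Reagents that add atoms: none
Why: Palladium-catalysed amidation of an alkenyl triflate (Buchwald–Hartwig-type C–N coupling) should work because oxidative addition into the electron-poor 2-trifloxy enone is easy and the wide-bite-angle ligand favours C–N reductive elimination with primary amides, while anhydrous carbonate leaves the alkynylsilane, oxirane and tertiary alcohol alone.

Step 10
Reactants: 17 (2E,4E)-5-cyclohexyl-N-{(1R,5S,6S)-5-hydroxy-2-oxo-5-[(trimethylsilyl)ethynyl]-7-oxabicyclo[4.1.0]hept-3-en-3-yl}penta-2,4-dienamide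
Product: 18 (2E,4E)-5-cyclohexyl-N-[(1R,5S,6S)-5-ethynyl-5-hydroxy-2-oxo-7-oxabicyclo[4.1.0]hept-3-en-3-yl]penta-2,4-dienamide
Conditions: TBAF, AcOH, THF, −20 → 0 °C
Reagents that add atoms: none
Why: Fluoride-mediated protiodesilylation of the alkynylsilane is fast at low temperature, and buffering with acetic acid keeps the medium near neutral so that the epoxy ketone and enamide should survive.

Step 11
Reactants: 18 (2E,4E)-5-cyclohexyl-N-[(1R,5S,6S)-5-ethynyl-5-hydroxy-2-oxo-7-oxabicyclo[4.1.0]hept-3-en-3-yl]penta-2,4-dienamide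
Product: 19 (2E,4E)-5-cyclohexyl-N-{(1R,5S,6S)-5-hydroxy-2-oxo-5-[(E)-2-(tributylstannyl)ethenyl]-7-oxabicyclo[4.1.0]hept-3-en-3-yl}penta-2,4-dienamide
Conditions: Bu3SnH (slow addition), PdCl2(PPh3)2 (cat.), THF, 0 °C
Reagents that add atoms: tributyltin hydride, CCCC[SnH](CCCC)CCCC
Why: Palladium-catalysed hydrostannation adds Sn–H syn across the terminal alkyne and, with a fully substituted propargylic carbon, should place tin on the terminal carbon to give the (E)-alkenylstannane faster than any Pd–H reduction of the enone at 0 °C.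

Step 12
Reactants: 20 cyclopentane-1,3-dione
Product: 21 2-nitrocyclopentane-1,3-dione (enol form, 3-hydroxy-2-nitrocyclopent-2-en-1-one)
Conditions: fuming HNO3, Et2O, −5 → 0 °C
Reagents that add atoms: nitric acid, O[N+](=O)[O-]
Why: Electrophilic nitration at C2 of the enolised cyclic 1,3-dione is a classical entry to 2-nitro-1,3-diones and has no regiochemical alternative.

Step 13
Reactants: 21 2-nitrocyclopentane-1,3-dione
Product: 22 2-amino-3-hydroxycyclopent-2-en-1-one hydrochloride
Conditions: H2 (1 atm), 10% Pd/C, HCl, MeOH, rt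
Reagents that add atoms: hydrogen chloride, Cl
Why: Catalytic hydrogenation of the nitro group gives the amine, which is trapped as its hydrochloride so that the α-amino dione cannot condense with itself.

Step 14
Reactants: 23 glutaconaldehyde potassium salt
Product: 24 (2E,4E)-5-bromopenta-2,4-dienal
Conditions: PPh3, Br2, CH2Cl2, 0 °C; then 23, 0 °C → rt
Reagents that add atoms: bromine (used as Ph3PBr2 made in the flask), BrBr
Why: O-Phosphonium activation of the dienolate by Ph3PBr2 followed by bromide addition–elimination (deoxybromination of a vinylogous acid) should give the 5-bromodienal, which equilibrates to the conjugated (2E,4E) isomer.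

Step 15
Reactants: 24 (2E,4E)-5-bromopenta-2,4-dienal
Product: 25 (2E,4E)-5-bromopenta-2,4-dienoic acid
Conditions: NaClO2, NaH2PO4, 2-methyl-2-butene, t-BuOH/H2O, 0 °C → rt
Reagents that add atoms: sodium chlorite, [Na+].[O-]Cl=O
Why: Pinnick oxidation converts the enal to the acid under buffered conditions that leave the bromodiene untouched, 2-methyl-2-butene removing the hypochlorous acid formed.

Step 16
Reactants: 25 (2E,4E)-5-bromopenta-2,4-dienoic acid; 22 2-amino-3-hydroxycyclopent-2-en-1-one hydrochloride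
Product: 27 (2E,4E)-5-bromo-N-(2-hydroxy-5-oxocyclopent-1-en-1-yl)penta-2,4-dienamide, via benzotriazolyl ester 26 (not isolated)
Conditions: EDC·HCl, HOBt, Et3N, DMF, 0 °C → rt
Reagents that add atoms: none
Why: Carbodiimide/HOBt amide coupling, in which the amine freed from its hydrochloride is acylated by the active ester and any O-acyl enol isomer rearranges to the more stable N-acyl vinylogous acid.

Step 17
Reactants: 19 (2E,4E)-5-cyclohexyl-N-{(1R,5S,6S)-5-hydroxy-2-oxo-5-[(E)-2-(tributylstannyl)ethenyl]-7-oxabicyclo[4.1.0]hept-3-en-3-yl}penta-2,4-dienamide; 27 (2E,4E)-5-bromo-N-(2-hydroxy-5-oxocyclopent-1-en-1-yl)penta-2,4-dienamide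
Product: 28 (2E,4E)-5-cyclohexyl-N-[(1R,5R,6S)-5-hydroxy-5-{(1E,3E,5E)-7-[(2-hydroxy-5-oxocyclopent-1-en-1-yl)amino]-7-oxohepta-1,3,5-trien-1-yl}-2-oxo-7-oxabicyclo[4.1.0]hept-3-en-3-yl]penta-2,4-dienamide (target)
Conditions: PdCl2(MeCN)2 (cat.), DMF, rt, dark
Reagents that add atoms: none
Why: Stille cross-coupling of an (E)-alkenylstannane with an (E)-alkenyl bromide proceeds with retention at both sp2 carbons and, under ligand-free Pd(II) in DMF at room temperature, should tolerate the free alcohol, enol and N–H groups and give the all-(E) triene.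

**Compound list**

1 | (1S,2S)-3-bromocyclohexa-3,5-diene-1,2-diol | O[C@H]1C=CC=C(Br)[C@H]1O | starting material
2 | 2,2-dimethoxypropane | COC(C)(C)OC | starting material
3 | (3aS,7aS)-4-bromo-2,2-dimethyl-3a,7a-dihydro-1,3-benzodioxole | CC1(C)O[C@H]2C=CC=C(Br)[C@H]2O1 | intermediate
4 | ethynyltrimethylsilane | C#C[Si](C)(C)C | starting material
5 | (3aR,7aS)-2,2-dimethyl-4-[(trimethylsilyl)ethynyl]-3a,7a-dihydro-1,3-benzodioxole | CC1(C)O[C@H]2C=CC=C(C#C[Si](C)(C)C)[C@H]2O1 | intermediate
6 | dioxygen | O=O | starting material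
7 | (3aS,4R,7R,7aR)-2,2-dimethyl-4-[(trimethylsilyl)ethynyl]-3a,4,7,7a-tetrahydro-4,7-epidioxy-1,3-benzodioxole | CC1(C)O[C@H]2[C@H]3C=C[C@](C#C[Si](C)(C)C)(OO3)[C@H]2O1 | intermediate
8 | (3aR,7R,7aS)-7-hydroxy-2,2-dimethyl-7-[(trimethylsilyl)ethynyl]-7,7a-dihydro-1,3-benzodioxol-4(3aH)-one | CC1(C)O[C@H]2C(=O)C=C[C@](C#C[Si](C)(C)C)(O)[C@H]2O1 | intermediate
9 | (3aR,5R,6S,7S,7aS)-5,6-epoxy-7-hydroxy-2,2-dimethyl-7-[(trimethylsilyl)ethynyl]hexahydro-1,3-benzodioxol-4-one | CC1(C)O[C@H]2C(=O)[C@@H]3O[C@@H]3[C@](C#C[Si](C)(C)C)(O)[C@H]2O1 | intermediate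
10 | (1R,5S,6S)-3,5-dihydroxy-5-[(trimethylsilyl)ethynyl]-7-oxabicyclo[4.1.0]hept-3-en-2-one (diosphenol) | OC1=C[C@](O)(C#C[Si](C)(C)C)[C@H]2O[C@H]2C1=O | intermediate
11 | (1R,5S,6S)-5-hydroxy-2-oxo-5-[(trimethylsilyl)ethynyl]-7-oxabicyclo[4.1.0]hept-3-en-3-yl trifluoromethanesulfonate | FC(F)(F)S(=O)(=O)OC1=C[C@](O)(C#C[Si](C)(C)C)[C@H]2O[C@H]2C1=O | intermediate
12 | cyclohexanecarbaldehyde | O=CC1CCCCC1 | starting material
13 | (triphenylphosphoranylidene)acetaldehyde | O=CC=P(c1ccccc1)(c1ccccc1)c1ccccc1 | starting material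
14 | (E)-3-cyclohexylprop-2-enal | O=C/C=C/C1CCCCC1 | intermediate
15 | diethyl (2-amino-2-oxoethyl)phosphonate | CCOP(=O)(CC(N)=O)OCC | starting material
16 | (2E,4E)-5-cyclohexylpenta-2,4-dienamide | NC(=O)/C=C/C=C/C1CCCCC1 | intermediate
17 | (2E,4E)-5-cyclohexyl-N-{(1R,5S,6S)-5-hydroxy-2-oxo-5-[(trimethylsilyl)ethynyl]-7-oxabicyclo[4.1.0]hept-3-en-3-yl}penta-2,4-dienamide | O=C(/C=C/C=C/C1CCCCC1)NC1=C[C@](O)(C#C[Si](C)(C)C)[C@H]2O[C@H]2C1=O | intermediate
18 | (2E,4E)-5-cyclohexyl-N-[(1R,5S,6S)-5-ethynyl-5-hydroxy-2-oxo-7-oxabicyclo[4.1.0]hept-3-en-3-yl]penta-2,4-dienamide | O=C(/C=C/C=C/C1CCCCC1)NC1=C[C@](O)(C#C)[C@H]2O[C@H]2C1=O | intermediate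
19 | (2E,4E)-5-cyclohexyl-N-{(1R,5S,6S)-5-hydroxy-2-oxo-5-[(E)-2-(tributylstannyl)ethenyl]-7-oxabicyclo[4.1.0]hept-3-en-3-yl}penta-2,4-dienamide | O=C(/C=C/C=C/C1CCCCC1)NC1=C[C@](O)(/C=C/[Sn](CCCC)(CCCC)CCCC)[C@H]2O[C@H]2C1=O | intermediate
20 | cyclopentane-1,3-dione | O=C1CCC(=O)C1 | starting material
21 | 2-nitrocyclopentane-1,3-dione (enol form, 3-hydroxy-2-nitrocyclopent-2-en-1-one) | O=C1CCC(O)=C1[N+](=O)[O-] | intermediate
22 | 2-amino-3-hydroxycyclopent-2-en-1-one hydrochloride | NC1=C(O)CCC1=O.Cl | intermediate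
23 | glutaconaldehyde potassium salt (potassium (1E,3E)-5-oxopenta-1,3-dien-1-olate) | [K+].[O-]/C=C/C=C/C=O | starting material
24 | (2E,4E)-5-bromopenta-2,4-dienal | O=C/C=C/C=C/Br | intermediate
25 | (2E,4E)-5-bromopenta-2,4-dienoic acid | OC(=O)/C=C/C=C/Br | intermediate
26 | 1H-benzotriazol-1-yl (2E,4E)-5-bromopenta-2,4-dienoate | O=C(/C=C/C=C/Br)On1nnc2ccccc12 | intermediate
27 | (2E,4E)-5-bromo-N-(2-hydroxy-5-oxocyclopent-1-en-1-yl)penta-2,4-dienamide | O=C(/C=C/C=C/Br)NC1=C(O)CCC1=O | intermediate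
28 | (2E,4E)-5-cyclohexyl-N-[(1R,5R,6S)-5-hydroxy-5-{(1E,3E,5E)-7-[(2-hydroxy-5-oxocyclopent-1-en-1-yl)amino]-7-oxohepta-1,3,5-trien-1-yl}-2-oxo-7-oxabicyclo[4.1.0]hept-3-en-3-yl]penta-2,4-dienamide | O=C(/C=C/C=C/C1CCCCC1)NC1=C[C@](O)(/C=C/C=C/C=C/C(=O)NC2=C(O)CCC2=O)[C@H]2O[C@H]2C1=O | target

**Step count and risks**

Total: 17 steps. Longest linear sequence: 10 steps (steps 1–6, 9, 10, 11 and 17, from 1 to 28).

Steps most likely to fail:

Step 6. The risk is competitive enolisation toward the oxirane, or loss of water from the diosphenolate (aromatisation), before O-sulfonylation takes place. The fallback sets out from 8 and removes the acetonide before any oxirane is present. DBU in CH2Cl2 at 0 °C should effect the same E1cB elimination on the enone and give (S)-2,4-dihydroxy-4-[(trimethylsilyl)ethynyl]cyclohexa-2,5-dien-1-one F1. Triflation of its enol with PhNTf2 and Et3N in CH2Cl2 would give (3S)-3-hydroxy-6-oxo-3-[(trimethylsilyl)ethynyl]cyclohexa-1,4-dien-1-yl trifluoromethanesulfonate F2. Nucleophilic epoxidation with t-BuOOH and DBU in CH2Cl2 at −10 °C is expected to attack the unsubstituted C5=C6 arm of the cross-conjugated dienone, on the face of the hydrogen-bonding C4 hydroxyl. Facial control then rests on the hydroxyl alone. The sequence comes back to the route at 11.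

Step 9. The risk is slow C–N reductive elimination with the weakly nucleophilic conjugated primary amide, so that carbonate-induced degradation of the epoxy triflate or loss of the alkynyl silyl group outruns the coupling. The fallback sets out from 11 and introduces nitrogen and the acyl group separately. Coupling with benzophenone imine (Pd2(dba)3, Xantphos, Cs2CO3, dioxane) should give (1R,5S,6S)-3-[(diphenylmethylidene)amino]-5-hydroxy-5-[(trimethylsilyl)ethynyl]-7-oxabicyclo[4.1.0]hept-3-en-2-one F3. Brief hydrolysis with aqueous citric acid in THF at 0 °C would release (1R,5S,6S)-3-amino-5-hydroxy-5-[(trimethylsilyl)ethynyl]-7-oxabicyclo[4.1.0]hept-3-en-2-one F4. The acyl donor is made from 14 by Doebner–Knoevenagel condensation with malonic acid (pyridine, piperidine, 90 °C) to (2E,4E)-5-cyclohexylpenta-2,4-dienoic acid F5, which oxalyl chloride and catalytic DMF convert to (2E,4E)-5-cyclohexylpenta-2,4-dienoyl chloride F6. N-Acylation of F4 with F6 (pyridine, CH2Cl2, 0 °C) comes back to the route at 17.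

Step 11. The risk is Pd–H conjugate reduction of the amido-enone, or delivery of tin to the internal alkyne carbon. The fallback sets out from 18 and forms the C–C bond before the alkyne is reduced. Sonogashira coupling of 18 with 27 (Pd(PPh3)4, CuI, Et3N, THF, rt) should give (2E,4E)-5-cyclohexyl-N-[(1R,5S,6S)-5-hydroxy-5-{(3E,5E)-7-[(2-hydroxy-5-oxocyclopent-1-en-1-yl)amino]-7-oxohepta-3,5-dien-1-yn-1-yl}-2-oxo-7-oxabicyclo[4.1.0]hept-3-en-3-yl]penta-2,4-dienamide F7. Ruthenium-catalysed trans-hydrosilylation ([Cp*Ru(MeCN)3]PF6, (EtO)3SiH, CH2Cl2, 0 °C) would give (2E,4E)-5-cyclohexyl-N-[(1R,5S,6S)-5-hydroxy-5-{(1Z,3E,5E)-7-[(2-hydroxy-5-oxocyclopent-1-en-1-yl)amino]-7-oxo-2-(triethoxysilyl)hepta-1,3,5-trien-1-yl}-2-oxo-7-oxabicyclo[4.1.0]hept-3-en-3-yl]penta-2,4-dienamide F8. Either silane regioisomer converges in the next operation. Protodesilylation with AgF in THF/MeOH/H2O at rt in the dark replaces silicon by hydrogen with retention and comes back to the route at 28.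

**Further compounds**

F1 | step 6 | (S)-2,4-dihydroxy-4-[(trimethylsilyl)ethynyl]cyclohexa-2,5-dien-1-one | OC1=C[C@](O)(C#C[Si](C)(C)C)C=CC1=O
F2 | step 6 | (3S)-3-hydroxy-6-oxo-3-[(trimethylsilyl)ethynyl]cyclohexa-1,4-dien-1-yl trifluoromethanesulfonate | FC(F)(F)S(=O)(=O)OC1=C[C@](O)(C#C[Si](C)(C)C)C=CC1=O
F3 | step 9 | (1R,5S,6S)-3-[(diphenylmethylidene)amino]-5-hydroxy-5-[(trimethylsilyl)ethynyl]-7-oxabicyclo[4.1.0]hept-3-en-2-one | C(=NC1=C[C@](O)(C#C[Si](C)(C)C)[C@H]2O[C@H]2C1=O)(c1ccccc1)c1ccccc1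
F4 | step 9 | (1R,5S,6S)-3-amino-5-hydroxy-5-[(trimethylsilyl)ethynyl]-7-oxabicyclo[4.1.0]hept-3-en-2-one | NC1=C[C@](O)(C#C[Si](C)(C)C)[C@H]2O[C@H]2C1=O
F5 | step 9 | (2E,4E)-5-cyclohexylpenta-2,4-dienoic acid | OC(=O)/C=C/C=C/C1CCCCC1
F6 | step 9 | (2E,4E)-5-cyclohexylpenta-2,4-dienoyl chloride | O=C(Cl)/C=C/C=C/C1CCCCC1
F7 | step 11 | (2E,4E)-5-cyclohexyl-N-[(1R,5S,6S)-5-hydroxy-5-{(3E,5E)-7-[(2-hydroxy-5-oxocyclopent-1-en-1-yl)amino]-7-oxohepta-3,5-dien-1-yn-1-yl}-2-oxo-7-oxabicyclo[4.1.0]hept-3-en-3-yl]penta-2,4-dienamide | O=C(/C=C/C=C/C1CCCCC1)NC1=C[C@](O)(C#C/C=C/C=C/C(=O)NC2=C(O)CCC2=O)[C@H]2O[C@H]2C1=O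
F8 | step 11 | (2E,4E)-5-cyclohexyl-N-[(1R,5S,6S)-5-hydroxy-5-{(1Z,3E,5E)-7-[(2-hydroxy-5-oxocyclopent-1-en-1-yl)amino]-7-oxo-2-(triethoxysilyl)hepta-1,3,5-trien-1-yl}-2-oxo-7-oxabicyclo[4.1.0]hept-3-en-3-yl]penta-2,4-dienamide | O=C(/C=C/C=C/C1CCCCC1)NC1=C[C@](O)(/C=C(\[Si](OCC)(OCC)OCC)/C=C/C=C/C(=O)NC2=C(O)CCC2=O)[C@H]2O[C@H]2C1=O
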